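| flask | starting material | coupling partner | free catalyst | remark | time |
|---|---|---|---|---|---|
| zeta | 0.073 M | 1.1 equiv | 0.2 mol% | run made earlier |  |
| theta | 0.073 M | 0.55 equiv | 0.2 mol% | run made earlier |  |
| epsilon | 0.073 M | 0.83 equiv | 0.2 mol% | run made earlier |  |
| eta | 0.11 M | 1.1 equiv | 0.2 mol% | run made earlier |  |
| ochre | 0.073 M | 1.10 equiv (fed, over 5.00 min) | 0.2 mol% | a stirred flask in which coupling partner is dosed at a steady rate over 5.00 min without added volume, worked up at 5.0 min | 5.0 min |
| blue | 0.073 M | 1.10 equiv | 0.2 mol% | everything together in a closed stirred flask, run for 5.0 min | 5.0 min |
| violet | 0.073 M (fed, over 5.00 min) | 1.10 equiv | 0.2 mol% | all but starting material at the start; starting material goes in evenly over 5.00 min, the run ends at 5.0 min | 5.0 min |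
| red | 0.073 M | 1.10 equiv | 0.2 mol% | one stirred flow tank at steady state, fed with the mixture as stated, mean residence time 5.0 min |  |

| zeta: time / min | zeta: target / % | theta: time / min | theta: target / % | epsilon: time / min | epsilon: target / % | eta: time / min | eta: target / % |
|---|---|---|---|---|---|---|---|
| 1.33 | 21.9 | 0.250 | 1.3 | 0.250 | 3.8 | 0.250 | 6.4 |
| 2.50 | 37.5 | 0.500 | 4.7 | 0.500 | 5.9 | 0.500 | 11.4 |
| 4.00 | 52.9 | 1.33 | 11.8 | 1.33 | 17.7 | 1.33 | 28.0 |
| 5.00 | 61.8 | 3.00 | 24.6 | 3.00 | 34.1 | 3.00 | 55.8 |

(each reading ± 0.5 percentage points)

- the stated concentrations are those of everything mixed, before any reaction; amounts are the same in each set-up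
- the analysis behind the earlier runs scatters by 0.5 percentage points, standard deviation
- the feed brings no volume worth counting
- the earlier runs were made in a closed, stirred flask

- the set-up with the highest amount of target at the outlet or at the end, in percent of the starting material put in ("none" if the first two lie within 2 percentage points) (ochre / blue / violet / red / none)
- amount of target at the outlet or at the end, in percent of the starting material put in, ochre
- amount of target at the outlet or at the end, in percent of the starting material put in, blue
- amount of target at the outlet or at the end, in percent of the starting material put in, violet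
- amount of target at the outlet or at the end, in percent of the starting material put in, red

**Partner constant.** 0.165 min⁻¹ is the partner constant λ, the logarithm of charged over remaining coupling partner divided by time, as we read it from the last zeta reading, counting one partner spent per target formed. The zeta reading at 2.50 min gives 0.167 min⁻¹, so in zeta the partner decays in a pseudo-first-order way. Theta gives 0.198 min⁻¹ at 3.00 min, more than zeta, so λ read from these readings changes with the charge, and we carry it as an estimate.

**Our reckoning.** Blue repeats zeta, so we take 61.8%. The tank balance of partner gives red 49.7%, and the same constant under a steady feed gives ochre 35.1%.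

**Violet bracket.** Violet has blue's partner but less starting material in the flask, so blue's 61.8% is our bound from above. For the bound from below, the feed brings 0.200 min⁻¹ of the charge while the partner demands 0.182 min⁻¹, so the stock can build. Zeta's readings show λ steady with the stock of starting material as low as 38.2% of the charge, a stock which the feed reaches at 1.91 min. If nothing reacts before then and λ holds afterwards, violet gives 43.9%. We commit to the middle, 52.9%, with blue best.

**The forecast.** It also names blue, with 36.5% for ochre, 61.8% for blue and 49% for red, on the view that “product appears to replace consumed partner”. Its 36.5% for violet, range 33% to 42%, stands below our bracket.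

**The flask.** Ochre gives 37.5%, blue 62.1%, violet 51.6% and red 50.5%, so blue is best and violet lies inside the bracket.

    coupling partner + free catalyst ⇌ catalyst intermediate A (K = 1.40 L mol⁻¹, k = 380 L mol⁻¹ s⁻¹)
    catalyst intermediate A → released group + catalyst intermediate B (k = 19.0 s⁻¹)
    catalyst intermediate B ⇌ catalyst intermediate C (K = 23.0, k = 40.0 s⁻¹)
    starting material + catalyst intermediate C → catalyst intermediate D (k = 210 L mol⁻¹ s⁻¹)
    catalyst intermediate D → free catalyst + target (k = 23.0 s⁻¹)

**Slow stock.** The slow dosing of starting material accounts for part of violet's result, taking it from 62.1% to 51.6%, while in blue part of what is missing goes to the back reaction of catalyst intermediate A, acting together with the time allowed, for without that back reaction blue gives 99.7%. At 2.50 min violet held 26.0% of starting material, less than the lowest stock read from zeta, and it ended with 53% of its partner, more than the 43.8% that λ leaves. On the neighbour of ochre fed 1.90 equiv of partner, λ gives 60.6%, and that flask gives 57.8%.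

The readings were computed for an exercise, noise included.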